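**Plan**

Atisane numbering: C1–C3 lactone chain, C5 CH(isopropenyl), C6/C7 CH2, C8 all-carbon bridgehead, C9 C–O, C10 C–CH3 (C20), C11 CH2, C12 CH bridgehead, C13 CH2, C14 CHOAc, C15 C=O, C16=C17.
Cuts, in retrosynthetic order: C16=C17 (Mannich methylenation), the acetate and C14–H, C11–C12 (radical conjugate cyclisation), O–CH3 on C15, C9–O together with C11–I (iodolactonisation), C7–C8 (dearomatising alkylation), C8–C9 (Negishi coupling), C9–C11, C10–C1 and C10–C20.
Feature: the carbocycle C8–C14–C13–C12–C16–C15 carries oxygen on both carbons that flank quaternary C8, so it is a C2-dialkylated resorcinol ring. In its dienone form C12 is the β-carbon of the C14 carbonyl and lies para to C8, so the bicyclo[2.2.2]octane lacks only the bond from C12 to C11, the single CH2 on neighbouring C9.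
Forward: the ring of (R)-carvone is dialkylated at C10 and cut open to the chain C7–C6–C5–C10–C9. The resorcinol is joined at C9, ring B closes with loss of aromaticity, then the δ-lactone closes, then the bicyclo[2.2.2]octene.
Stereochemistry: C5 comes from (R)-carvone, C10 from alkylation anti to the isopropenyl group, and C9 from same-face delivery of the tethered carboxyl group. C8 is set by methylation of the only exposed ring oxygen, C12 by the bridge geometry, and C14 by ketyl reduction to the less hindered carbinol.

Key step: step 17

Assumption: the two keto tautomers of the spiro-enediones 26 and 27 (C12=C13 or C12=C16) interconvert through one common dienolate, so each is drawn as a single tautomer and the C8 descriptor in those two SMILES has no lasting meaning.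

**Step 1**
Reactants: 1 (R)-(−)-carvone
Product: 3 trans-6-methylcarvone, via lithium enolate 2 (not isolated)
Conditions: LiN(i-Pr)2, THF, −78 °C; MeI, −78 → 0 °C
Reagents that add atoms: iodomethane, CI
Why: Kinetic α′-deprotonation gives the cross-conjugated enolate, and its C-methylation (enolate alkylation) brings in C20; the new centre is flattened again in step 2, so its configuration does not matter.

**Step 2**
Reactants: 3 trans-6-methylcarvone
Product: 5 6-allyl-6-methylcarvone, via lithium enolate 4 (not isolated)
Conditions: LiN(i-Pr)2, THF, −78 °C; allyl bromide, DMPU, −78 °C → rt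
Reagents that add atoms: allyl bromide, C=CCBr
Why: In this enolate alkylation the electrophile approaches the tetrasubstituted enolate on the face opposite the neighbouring isopropenyl group, which sets C10 with the three-carbon chain trans and the methyl group cis to the isopropenyl group.

**Step 3**
Reactants: 5 6-allyl-6-methylcarvone
Product: 6 epoxy ketone
Conditions: 30% H2O2, NaOH (cat.), MeOH, 0 °C
Reagents that add atoms: hydrogen peroxide, OO
Why: Weitz–Scheffer nucleophilic epoxidation attacks only the electron-poor enone double bond and leaves the allyl and isopropenyl groups alone; the epoxide configuration is erased in step 4.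

**Step 4**
Reactants: 6 epoxy ketone
Product: 8 acid aldehyde, via keto diol 7 (not isolated)
Conditions: dilute H2SO4, THF–H2O, rt; then NaIO4, rt
Reagents that add atoms: water, O
Why: Acid-catalysed epoxide hydrolysis followed by Malaprade periodate cleavage of the α,β-dihydroxy ketone cuts both C–C bonds at the former methyl-bearing ring carbon, which gives the C9 acid and the C7 aldehyde without touching C5 or C10.

**Step 5**
Reactants: 8 acid aldehyde
Product: 10 δ-lactone, via hydroxy acid 9 (not isolated)
Conditions: NaBH4, MeOH, 0 °C; then 1 M HCl, rt
Reagents that add atoms: none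
Why: Borohydride reduces only the aldehyde, and acid-induced lactonisation, helped by the quaternary C10, stores C7–O and C9=O in one six-membered ring.

**Step 6**
Reactants: 10 δ-lactone
Product: 11 hydroxy methyl ketone
Conditions: MeLi, Et2O–THF, −78 °C; then H2O
Reagents that add atoms: methyllithium, [Li]C
Why: This is a single addition of an organolithium to a lactone, in which the hindered tetrahedral alkoxide survives at low temperature, so C11 enters once and the quench frees the C7 alcohol.

**Step 7**
Reactants: 11 hydroxy methyl ketone
Product: 12 chloro ketone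
Conditions: PPh3, CCl4, CH2Cl2, 40 °C
Reagents that add atoms: carbon tetrachloride, ClC(Cl)(Cl)Cl
Why: The Appel reaction converts the primary alcohol of the open hydroxy-ketone form into a chloride, a leaving group that stays inert in steps 8 to 13.

**Step 8**
Reactants: 12 chloro ketone
Product: 14 enol triflate, via potassium enolate 13 (not isolated)
Conditions: KN(SiMe3)2, THF, −78 °C; PhNTf2, −78 → 0 °C
Reagents that add atoms: N-phenylbis(trifluoromethanesulfonimide), O=S(=O)(N(c1ccccc1)S(=O)(=O)C(F)(F)F)C(F)(F)F
Why: C10 is quaternary, so deprotonation can occur only at C11, and O-sulfonylation of that enolate gives the terminal enol triflate before the distant chloride can react at this temperature.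

**Step 9**
Reactants: 15 resorcinol
Product: 16 1,3-bis(methoxymethoxy)benzene
Conditions: NaH, MOMCl, DMF, 0 °C → rt
Reagents that add atoms: chloromethyl methyl ether, COCCl
Why: Williamson-type O-alkylation protects both phenols as acetals, and these later direct lithiation to the carbon between them.

**Step 10**
Reactants: 14 enol triflate; 16 1,3-bis(methoxymethoxy)benzene
Product: 19 α-aryl alkene, via aryllithium 17 (not isolated), via arylzinc chloride 18 (not isolated)
Conditions: 16, n-BuLi, THF, 0 °C; ZnCl2, 0 °C → rt; then 14, Pd(OAc)2, SPhos, THF, 60 °C
Reagents that add atoms: none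
Why: Directed ortho-metalation between the two acetals, transmetalation to zinc and Negishi coupling form C8–C9 and give the C9=C11 alkene without addition to a doubly flanked aryl ketone; bulky biaryl phosphines are established for di-ortho-substituted arylzincs, and the alkyl chloride is inert to zerovalent palladium.

**Step 11**
Reactants: 19 α-aryl alkene
Product: 21 primary alcohol, via B-alkyl-9-BBN adduct 20 (not isolated)
Conditions: 9-BBN, THF, 0 °C → rt; then NaOH, H2O2, 0 °C
Reagents that add atoms: hydrogen peroxide, OO
Why: In this hydroboration–oxidation 9-BBN selects the monosubstituted allyl double bond over the two 1,1-disubstituted alkenes and places boron on the terminal carbon C3.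

**Step 12**
Reactants: 21 primary alcohol
Product: 23 carboxylic acid, via aldehyde 22 (not isolated)
Conditions: TEMPO (cat.), PhI(OAc)2, MeCN–H2O, rt
Reagents that add atoms: water, O
Why: Oxoammonium-catalysed oxidation takes the primary alcohol through the aldehyde hydrate to the C3 acid and tolerates alkenes, aryl acetals and the alkyl chloride.

**Step 13**
Reactants: 23 carboxylic acid
Product: 24 resorcinol acid
Conditions: ZnBr2, n-PrSH, CH2Cl2, 0 °C → rt
Reagents that add atoms: none
Why: Lewis acid and thiol cleave the aryl MOM ethers, and the thiol captures the formaldehyde unit as a dithioacetal, so it cannot hydroxymethylate the free resorcinol and no strong Brønsted acid meets the electron-rich alkene.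

**Step 14**
Reactants: 24 resorcinol acid
Product: 26 spiro-enedione acid, via primary iodide 25 (not isolated)
Conditions: t-BuOK (3 equiv), NaI (cat.), t-BuOH–THF, high dilution, 60 °C; then 1 M HCl to pH 3
Reagents that add atoms: none
Why: After Finkelstein exchange the resorcinolate is alkylated at its C2 carbon (alkylative dearomatisation, 6-exo-tet), which forms C7–C8 and ring B; closure through oxygen or through any other ring carbon would need an eight-membered ring, and because the two ring oxygens are equivalent no configuration at C8 has to be controlled here.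

**Step 15**
Reactants: 26 spiro-enedione acid
Product: 27 iodomethyl lactone enedione
Conditions: NIS, CH2Cl2, 0 °C, dark
Reagents that add atoms: N-iodosuccinimide, O=C1CCC(=O)N1I
Why: In this 6-exo iodolactonisation the carboxyl oxygen can reach C9 only on the face that carries its own chain, since the opposite face is flanked by the axial C20 methyl and the axial spiro carbon, so C9 is set with O cis to C1 and CH2I equatorial; iodine is chosen because iodonium formation on the isopropenyl group is reversible, and the neutral medium keeps the enedione in its unreactive keto form.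

**Step 16**
Reactants: 27 iodomethyl lactone enedione
Product: 29 spiro-dienone iodomethyl lactone, via potassium dienolate 28 (not isolated)
Conditions: KN(SiMe3)2 (1 equiv), THF, −78 °C; MeOTf, −78 °C
Reagents that add atoms: methyl trifluoromethanesulfonate, COS(=O)(=O)C(F)(F)F
Why: This is O-alkylation of a doubly vinylogous carboxylate with a hard electrophile: the equatorial CH2I now locks ring B in one chair, and the oxygen on the axial ring carbon is buried under ring B against C20, where a methyl group would collide with it, so methylation goes to the exposed oxygen on the equatorial carbon and fixes C8 with C15–OCH3 and C14=O; at −78 °C the neopentyl iodide is not displaced.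

**Step 17**
Reactants: 29 spiro-dienone iodomethyl lactone
Product: 30 15-methoxy bicyclo[2.2.2]oct-15-en-14-one lactone
Conditions: Bu3SnH (slow addition), AIBN, benzene, 80 °C, 5 mM
Reagents that add atoms: none
Why: The tributyltin radical abstracts iodine from the neopentyl C11–I bond, the primary C11 radical adds to C12, the β-carbon of the C14 dienone, and the resulting C13 radical, stabilised by the C14 carbonyl, takes hydrogen from Bu3SnH, which carries the chain. The closest known reaction type is the reductive intramolecular Giese addition (tin hydride conjugate cyclisation) of alkyl halides onto cyclohexenones and cyclohexadienones, which gives bridged bicyclooctanones. The one new ring closes in a six-membered mode, 6-exo-trig when counted through C9–C8–C15–C16 and 6-endo-trig when counted through C9–C8–C14–C13, and it completes the bicyclo[2.2.2]octene. C12 is the only new stereocentre and is fixed by C8 and C9, because the equatorial C11 arm lies over one face of the dienone and a bridge can form only there. C12 must win over C13 (five-membered closure to an allyl radical), over the isopropenyl group and over direct reduction: the nucleophilic radical prefers the β-carbon with the large LUMO coefficient, radicals with the carbonyl inside the chain are known to close endo, the isopropenyl group is 1,3-diequatorial to C11 in the locked chair and out of reach, and slow addition keeps the stannane concentration low. Folding of the flat dienone also moves the C14 oxygen away from the axial C20 methyl, so strain release helps the closure.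

**Step 18**
Reactants: 30 15-methoxy bicyclo[2.2.2]oct-15-en-14-one lactone
Product: 31 14-alcohol
Conditions: SmI2 (2.2 equiv), H2O, THF, 0 °C
Reagents that add atoms: none
Why: Single-electron (ketyl) reduction gives the more stable carbinol: the oxygen settles on the open side that faces the C15–C16 bridge, and the small proton enters from the side crowded by C20 and C10, which sets C14 as in the target, whereas hydride reagents would attack from the open side; the limited amount of samarium diiodide spares the lactone.

**Step 19**
Reactants: 31 14-alcohol
Product: 32 14-acetate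
Conditions: Ac2O, DMAP (cat.), pyridine, rt
Reagents that add atoms: acetic anhydride, CC(=O)OC(C)=O
Why: DMAP-catalysed acylation of the secondary alcohol proceeds with retention at C14, and the base-stable methyl enol ether and lactone are unaffected.

**Step 20**
Reactants: 32 14-acetate
Product: 35 crotobarin, via Mannich base 33 (not isolated), via methiodide 34 (not isolated)
Conditions: [Me2N=CH2]I, CH2Cl2, rt; MeI, rt; then aq NaHCO3, CH2Cl2, rt
Reagents that add atoms: N,N-dimethylmethyleneiminium iodide, C[N+](C)=C.[I-]
Why: The enol ether attacks the iminium salt at C16 (Mannich reaction) and iodide removes the O-methyl group to unveil the C15 ketone, then quaternisation and mild base trigger β-elimination to the C16=C17 enone; C8 carries no hydrogen, so the C14 acetate cannot be eliminated.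

**Compound list**

1 | (R)-(−)-carvone | CC1=CC[C@H](CC1=O)C(=C)C | starting material
2 | lithium cross-conjugated enolate of carvone | CC1=CC[C@H](C=C1O[Li])C(=C)C | intermediate
3 | trans-6-methylcarvone (new methyl on the future C10, trans to the isopropenyl group) | C[C@H]1[C@H](C(=C)C)CC=C(C)C1=O | intermediate
4 | lithium enolate of 6-methylcarvone (tetrasubstituted) | CC1=C(O[Li])C(C)=CC[C@H]1C(C)=C | intermediate
5 | 6-allyl-6-methylcarvone (allyl trans, methyl cis to the isopropenyl group) | C=CC[C@@]1(C)[C@H](C(=C)C)CC=C(C)C1=O | intermediate
6 | 2,3-epoxide of 5 (oxirane drawn anti to the isopropenyl group) | C=CC[C@@]1(C)[C@H](C(=C)C)C[C@H]2O[C@@]2(C)C1=O | intermediate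
7 | 2,3-dihydroxy ketone from trans opening of 6 | C=CC[C@@]1(C)[C@H](C(=C)C)C[C@H](O)[C@@](C)(O)C1=O | intermediate
8 | 2-allyl-2-methyl-5-oxo-3-(prop-1-en-2-yl)pentanoic acid (C9 acid, C7 aldehyde; C5 and C10 as in the target) | OC(=O)[C@@](C)(CC=C)[C@@H](CC=O)C(C)=C | intermediate
9 | 2-allyl-5-hydroxy-2-methyl-3-(prop-1-en-2-yl)pentanoic acid | OC(=O)[C@@](C)(CC=C)[C@@H](CCO)C(C)=C | intermediate
10 | 3-allyl-3-methyl-4-(prop-1-en-2-yl)oxan-2-one (allyl trans to the isopropenyl group) | O=C1OCC[C@@H](C(C)=C)[C@]1(C)CC=C | intermediate
11 | 3-allyl-6-hydroxy-3-methyl-4-(prop-1-en-2-yl)hexan-2-one | CC(=O)[C@@](C)(CC=C)[C@@H](CCO)C(C)=C | intermediate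
12 | 3-allyl-6-chloro-3-methyl-4-(prop-1-en-2-yl)hexan-2-one | CC(=O)[C@@](C)(CC=C)[C@@H](CCCl)C(C)=C | intermediate
13 | potassium enolate of 12 | C=C(O[K])[C@@](C)(CC=C)[C@@H](CCCl)C(C)=C | intermediate
14 | 3-allyl-6-chloro-3-methyl-4-(prop-1-en-2-yl)hex-1-en-2-yl triflate | C=C(OS(=O)(=O)C(F)(F)F)[C@@](C)(CC=C)[C@@H](CCCl)C(C)=C | intermediate
15 | resorcinol | Oc1cccc(O)c1 | starting material
16 | 1,3-bis(methoxymethoxy)benzene | COCOc1cccc(OCOC)c1 | intermediate
17 | 2,6-bis(methoxymethoxy)phenyllithium | [Li]c1c(OCOC)cccc1OCOC | intermediate
18 | 2,6-bis(methoxymethoxy)phenylzinc chloride | Cl[Zn]c1c(OCOC)cccc1OCOC | intermediate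
19 | 2-[3-allyl-6-chloro-3-methyl-4-(prop-1-en-2-yl)hex-1-en-2-yl]-1,3-bis(methoxymethoxy)benzene (C8–C9 joined, C9=C11) | C=C(c1c(OCOC)cccc1OCOC)[C@@](C)(CC=C)[C@@H](CCCl)C(C)=C | intermediate
20 | B-alkyl-9-BBN adduct of 19 (boron on C3) | C=C(c1c(OCOC)cccc1OCOC)[C@@](C)(CCCB1C2CCCC1CCC2)[C@@H](CCCl)C(C)=C | intermediate
21 | C3 primary alcohol | C=C(c1c(OCOC)cccc1OCOC)[C@@](C)(CCCO)[C@@H](CCCl)C(C)=C | intermediate
22 | C3 aldehyde | C=C(c1c(OCOC)cccc1OCOC)[C@@](C)(CCC=O)[C@@H](CCCl)C(C)=C | intermediate
23 | C3 carboxylic acid | C=C(c1c(OCOC)cccc1OCOC)[C@@](C)(CCC(=O)O)[C@@H](CCCl)C(C)=C | intermediate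
24 | resorcinol acid with C7 chloride | C=C(c1c(O)cccc1O)[C@@](C)(CCC(=O)O)[C@@H](CCCl)C(C)=C | intermediate
25 | resorcinol acid with C7 iodide | C=C(c1c(O)cccc1O)[C@@](C)(CCC(=O)O)[C@@H](CCI)C(C)=C | intermediate
26 | spiro[5.5]undecene-dione acid: ring B closed, C9=C11 exocyclic, spiro ring a cyclohex-4-ene-1,3-dione (one tautomer drawn) | O=C1CC=CC(=O)[C@]12CC[C@@H](C(C)=C)[C@](C)(CCC(=O)O)C2=C | intermediate
27 | iodomethyl δ-lactone enedione: lactone cis-fused on C9–C10, O9 axial, CH2I equatorial (one tautomer drawn) | O=C1CC=CC(=O)[C@]12CC[C@@H](C(C)=C)[C@]3(C)CCC(=O)O[C@]23CI | intermediate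
28 | potassium dienolate of 27 (drawn with potassium on O15) | [K]OC1=CC=CC(=O)[C@]12CC[C@@H](C(C)=C)[C@]3(C)CCC(=O)O[C@]23CI | intermediate
29 | spirocyclohexa-2,4-dienone iodomethyl lactone: C14=O on the axial ring carbon, OCH3 on the equatorial C15 | COC1=CC=CC(=O)[C@]12CC[C@@H](C(C)=C)[C@]3(C)CCC(=O)O[C@]23CI | intermediate
30 | bicyclo[2.2.2]octenone lactone: C14 ketone, C15(OCH3)=C16 enol ether, C11–C12 closed | C1=C(OC)[C@]23CC[C@@H](C(=C)C)[C@]4(C)CCC(=O)O[C@@]42C[C@H]1CC3=O | intermediate
31 | 14-alcohol, OH on the side of the C15–C16 bridge | C1=C(OC)[C@]23CC[C@@H](C(=C)C)[C@]4(C)CCC(=O)O[C@@]42C[C@H]1C[C@@H]3O | intermediate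
32 | 14-acetate of 31 | C1=C(OC)[C@]23CC[C@@H](C(=C)C)[C@]4(C)CCC(=O)O[C@@]42C[C@H]1C[C@@H]3OC(C)=O | intermediate
33 | 16-(dimethylaminomethyl) 15-ketone (both C16 epimers serve) | CN(C)CC1C(=O)[C@]23CC[C@@H](C(=C)C)[C@]4(C)CCC(=O)O[C@@]42C[C@H]1C[C@@H]3OC(C)=O | intermediate
34 | methiodide of 33 | C[N+](C)(C)CC1C(=O)[C@]23CC[C@@H](C(=C)C)[C@]4(C)CCC(=O)O[C@@]42C[C@H]1C[C@@H]3OC(C)=O.[I-] | intermediate
35 | crotobarin | C=C1C(=O)[C@]23CC[C@@H](C(=C)C)[C@]4(C)CCC(=O)O[C@@]42C[C@H]1C[C@@H]3OC(C)=O | target

Total step count: 20. Longest linear sequence: 19 (steps 1–8 and 10–20).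

**Steps most likely to fail**

Step 15. Electrophilic iodine may be consumed by slow enolisation and α-iodination of the enedione ring. Closure at the alkene between two quaternary carbons may also be so slow that the isopropenyl group is attacked irreversibly. The fallback replaces the halogen by selenium as both electrophile and radical leaving group. It sets out from 26. PhSeCl in CH2Cl2 at −78 °C adds to alkenes far faster than non-enolised ketones react, and capture by the carboxyl group gives the phenylselanylmethyl lactone enedione F1. The selenide is no leaving group, so O-methylation as in step 16 can be run without fear of internal alkylation and gives the phenylselanylmethyl lactone dienone F2. Bu3SnH and AIBN cleave the C11–Se bond and give the same C11 radical, so the route is rejoined at 30.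

Step 17. Hydrogen transfer to the primary radical may outrun the folding of the flat dienone. The radical may also close on C13 in a five-membered mode that leaves a delocalised allyl radical. The fallback cyclises before the ring oxygen is methylated. It sets out from 27. Bu3SnH and AIBN act on the enedione itself, whose acceptor is a plain enone in a non-planar ring, so attack at the α-carbon gains no allylic stabilisation and both tautomers give the same 14,15-diketone F3. The more exposed C15 carbonyl is then ketalised selectively with HC(OMe)3, MeOH and TsOH to the 15,15-dimethyl ketal F4. Me3SiOTf with i-Pr2NEt removes one methanol, and the route is rejoined at 30.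

Step 18. Three things may go wrong: facial selectivity in the protonation of the ketyl may be poor, the ketyl may rearrange through the neighbouring enol ether double bond (homoallyl to cyclopropylcarbinyl), or the δ-lactone may be over-reduced. The fallback is a two-electron reduction followed by redox equilibration. It sets out from 30. NaBH4 in MeOH delivers hydride from the open side and gives the 14-epi alcohol F5. The hydrogen-transfer catalyst (C5Ph5)Ru(CO)2Cl with catalytic t-BuOK in toluene then epimerises the carbinol reversibly through the ketone, which drains the crowded epimer into the less hindered one, and the route is rejoined at 31.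

**Further compounds**

F1 | step 15 | phenylselanylmethyl lactone enedione (selenium analogue of 27) | O=C1CC=CC(=O)[C@]12CC[C@@H](C(C)=C)[C@]3(C)CCC(=O)O[C@]23C[Se]c1ccccc1
F2 | step 15 | phenylselanylmethyl lactone dienone (selenium analogue of 29) | COC1=CC=CC(=O)[C@]12CC[C@@H](C(C)=C)[C@]3(C)CCC(=O)O[C@]23C[Se]c1ccccc1
F3 | step 17 | bicyclo[2.2.2]octane-14,15-dione lactone | C1C(=O)[C@]23CC[C@@H](C(=C)C)[C@]4(C)CCC(=O)O[C@@]42C[C@H]1CC3=O
F4 | step 17 | 15,15-dimethyl ketal of F3 | C1C(OC)(OC)[C@]23CC[C@@H](C(=C)C)[C@]4(C)CCC(=O)O[C@@]42C[C@H]1CC3=O
F5 | step 18 | 14-epi alcohol (OH on the side of the C9–C11 bridge) | C1=C(OC)[C@]23CC[C@@H](C(=C)C)[C@]4(C)CCC(=O)O[C@@]42C[C@H]1C[C@H]3O
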